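Zeta and gamma cannot both be the curve of this flask, although each was charged with 44 mM of reagent: at 3.00 min zeta read 23.1 % of single product and gamma 25.4 %.

| flask | substrate | reagent | remark | time |
|---|---|---|---|---|
| zeta | 40 mM | 44 mM | the very flask that is asked about, followed so far |  |
| gamma | 20 mM | 44 mM | run made earlier |  |
| flask | 40 mM | 44.0 mM |  | 3.0 h |

- zeta (time / min: single product / %): 0.667: 12.9; 1.33: 19.9; 3.00: 23.1; 6.00: 16.0; 12.0: 6.4; 25.0: 0.9; 50.0: 0.7
- gamma (time / min: single product / %): 0.667: 13.4; 1.50: 22.4; 3.00: 25.4; 8.00: 13.6; 15.0: 4.7; 30.0: 0.1; 80.0: 0

(readings scatter by 0.5 percentage points)

- time, not beyond 3.0 h, at which the flask holds most single product, in min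
- the amount of single product, in percent of the substrate charged, at that time

- the numbers in the tables scatter with a standard deviation of 0.5 percentage points
- steps that have been proposed: substrate + reagent -> single product + released group; reagent + single product -> bis adduct + released group; single product -> over-reaction product

The first chemist treats the reagent as constant, the pseudo-first-order view, so that a curve in percent ignores the substrate charge and gamma's 25.4 % stands for this flask. Her evidence is the first reading, at 0.667 min, where the runs show 12.9 % and 13.4 %, a gap of 0.5 percentage points.

The second chemist answers that this flask has zeta's charge, and that the gap at 3.00 min is 2.3 points against a scatter of 0.5 points. So he works with what is left. Call height kept the fraction of gamma's reading at that time that zeta still shows with 20.0 mM more substrate: as read, 0.909.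

The forecast takes his side, with 2.4 min and 23.4 %, holding that “The flask has the same charge as zeta, so zeta's own curve is the best guide”.

    substrate + reagent → single product + released group (k = 0.100 L mol⁻¹ s⁻¹)
    reagent + single product → bis adduct + released group (k = 0.0270 L mol⁻¹ s⁻¹)
    single product → over-reaction product (k = 0.00620 s⁻¹)

The flask peaks at 2.59 min with 22.7 %. Starting from gamma, changing the amount of substrate alone takes the height from 25.2 % to 22.7 %, while changing the time alone leaves 25.2 %. The first chemist's view stands at the earliest reading, at 0.667 min, where zeta and gamma lie 0.5 points apart against a scatter of 0.5 points. For the neighbour flask with 100 mM of substrate and this flask's reagent, the height kept, applied once per further 20.0 mM from this flask, gives 17.1 %, and that flask reaches 17.1 %.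

The earlier runs and the new flask stem from a simulated flask on assumed constants; noise was put on by code.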